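## Analysis of the target

The target 14 is a ter-naphthalene built from three 8-methoxynaphthalen-1-ol units. Unit A is bonded through its C2 to C2 of the central unit B (an ortho–ortho bond, each end next to a C1 hydroxyl), and unit B is bonded through its C4 to C4 of unit C (a para–para bond). There is no stereocentre; the C2(A)–C2(B) axis rotates freely and the C4(B)–C4(C) axis, a 1,1′-binaphthyl axis with only hydrogens ortho to it, is left undefined in the structure, so nothing stereochemical has to be controlled. The sensitive elements are the three peri-methoxy naphthols: they are electron rich and prone to air oxidation, above all as phenoxides, and units A and C each keep a free para or ortho carbon open to further coupling. The difficulty is regiochemical: three identical monomers must be joined by two different bonds, with unit B reacting at both its ortho and its para carbon, unit A only ortho and unit C only para. The strategy rests on the C2(A)–C2(B) bond being flanked by the C1 oxygens of both units while C4(B) is already occupied by unit C. An O–Si–O bridge between those two oxygens therefore puts C2(A) and C2(B), and no other pair of carbons, at the ends of a future seven-membered ring (C1(A), C2(A), C2(B), C1(B), O, Si, O).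

## Retrosynthetic reasoning

14 back to 13 and 12. No skeletal bond is cut. The acetal C–O bond on the oxygen of unit C (14 from 13) and the two Si–O bonds of the bridge (13 from 12) are broken last, because the free naphthols are the oxidation-sensitive part of the molecule. The forward steps must be non-oxidising and must avoid long-lived phenoxides: buffered fluoride first, then dilute acid.

12 back to 11. The C2(A)–C2(B) bond is cut. It is the only inter-unit bond with a hydroxyl on each side, so it is the only one a short tether through oxygen can deliver. Cutting here leaves one aryl bromide on unit A and an unfunctionalised C–H on unit B. The forward reaction is a palladium-catalysed intramolecular C–H arylation that must form this bond and close the seven-membered ring without cleaving the Si–O bonds.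

11 back to 8, 9 and 7 (through 10). The two Si–O bonds are cut. This reduces the problem to two phenols and dichlorodi(propan-2-yl)silane 9. Forward, the two chlorides must be displaced one after the other: the cheaper bromonaphthol 8 first, to give chlorosilane 10, then the more valuable dimer 7.

7 back to 6 and 4. The C4(B)–C4(C) bond is cut as a Suzuki–Miyaura disconnection. A direct oxidative dimerisation of 2 was not chosen for this bond because it offers no control of ortho versus para coupling and would leave two equivalent hydroxyls to be told apart statistically. The cross-coupling fixes para–para connectivity and delivers 7 with one free hydroxyl (unit B, from 4) and one protected hydroxyl (unit C, from 6).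

6 back to 5 and 4. The C–B bond and the O–CH2 bond are cut. Bromide 4 serves twice: directly as the electrophile for unit B, and after O-protection and borylation as the nucleophile for unit C, so one intermediate feeds both halves of 7.

4 and 8 back to 2 and 3. The C–Br bonds are cut. Both bromides come from the same monomer 2 and N-bromosuccinimide 3 under regiodivergent conditions: a polar solvent without additive for the para bromide 4, and secondary-amine catalysis in a non-polar solvent for the ortho bromide 8.

2 back to 1. One O–CH3 bond is cut. Naphthalene-1,8-diol 1 is commercially available, and forward a single methylation is needed, which the peri hydrogen bond of the monoanion favours.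

## Alternatives that were turned down

Alternative 1: The hydroxylated ring of unit A is cut at C1(A)–C8a(A). Unit A then traces back to the open-chain (Z)-2,4-diarylbut-3-enoic acid A2, attached through its α-carbon to C2 of a bis-benzylated B–C dimer. In the forward key step A2 is activated as a mixed anhydride under hot, carboxylate-buffered acylating conditions and eliminates to an aryl-conjugated vinylketene. Six-electron electrocyclisation onto the ring carbon ortho to the methoxy group and O-acylation then give naphthyl acetate A1.
- For: the A–B bond is an ordinary C–C bond from the start, so no biaryl coupling between two oxygenated carbons is needed. The ring closure is a classical, metal-free naphthol synthesis.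
- Against: the chain must have, or acquire in the flask, the Z geometry. Closure must occur at the crowded carbon between the side chain and the methoxy group, which is why a bromine has to block the carbon para to the methoxy group and be removed later. The new acetoxy group ends up peri to OMe and ortho to a bulky aryl. Installing a two-carbon acid handle at C2(B) and building the chain costs an estimated five to six steps, and acetate, benzyl ethers and bromide must all be removed.
- Comparison: on predictability of the bond-forming event itself, A1 formation is at least as strong as the chosen C–H arylation. The chosen strategy offers instead roughly half the step count and the use of one monomer, 2, for all three units.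

Alternative 2: The central ring is cut at C1(B)–C2(B) and C3(B)–C4(B). The oxygenated ring of unit B is then assembled from benzocyclobutenone A4, which carries unit C, and vinyllithium A5, which carries unit A. In the forward key step A5 adds to the ketone of A4, the alkoxide opens the four-membered ring to an ortho-quinodimethane, and six-electron closure gives tetralone A3 as a diastereomer mixture. A3 then has to be dehydrogenated to the naphthol and deprotected.
- For: it is the most convergent of the four plans. Both inter-unit bonds of unit B are defined by the building blocks, and the cascade runs at low temperature without a transition metal.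
- Against: A4 is a strained ketone whose preparation (aryne cycloaddition with the right orientation to the methoxy group, then placing unit C on the benzylic carbon) is long and itself uncertain. A5 needs a 2-acyl derivative of unit A, so the ortho-functionalisation problem of unit A is not avoided. A3 must be oxidised to an aromatic ring in a molecule holding three electron-rich naphthalenes, which is the kind of step the target's sensitivity argues against. Two stereocentres are made only to be destroyed.
- Comparison: A3 formation is stronger than the chosen route on convergence. The chosen strategy offers a redox-neutral skeleton assembly with no oxidation after the naphthalenes are in place, and a shorter path to its key-step precursor.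

Alternative 3: The hydroxylated ring of unit A is cut at C1(A)–C2(A) and C2(A)–C3(A). Unit A then arises from isocoumarin A7 and the benzylic Grignard reagent A8 built on C2(B) of the bis-protected dimer. In the forward key step A8 adds to the lactone carbonyl, the ring opens to a ketone with a pendant aldehyde enolate, and intramolecular aldol condensation with dehydration gives trimer A6, whose unit A hydroxyl is already free.
- For: it is convergent, delivers the naphthol at the right oxidation level, and A6 is a single acidic deprotection from 14, one step shorter at the end than the chosen route.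
- Against: A8 needs a one-carbon handle at C2(B) of 7 (ortho-formylation, protection, reduction and halogenation, an estimated four steps). Benzylic Grignard reagents of electron-rich ortho-alkoxybenzyl halides tend to couple with their own halide. The intermediate aryl benzyl ketone can take up a second equivalent of A8. A7 must be prepared separately in several steps.
- Comparison: regiocontrol is equal and the end game is better. The chosen strategy offers a shorter overall sequence (ten steps against an estimated fourteen or more) and draws every carbon of the skeleton from 2.

Key step: step 8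

Remark on the chemistry: the structure defines no axial configuration, so the C4(B)–C4(C) axis is treated as stereochemically undefined and no atroposelective step is planned.

## Route

Step 1
Reactants: 1 naphthalene-1,8-diol
Product: 2 8-methoxynaphthalen-1-ol
Conditions: MeI (1.05 equiv), K2CO3 (1.1 equiv), acetone, rt to reflux, Ar
Reagents that add atoms: iodomethane, CI
Why: Williamson O-methylation; the monoanion of 1 is stabilised by the peri O–H···O hydrogen bond, so the second hydroxyl is much less acidic and more hindered, and one equivalent of base and MeI should stop at the monoether.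

Step 2
Reactants: 2 8-methoxynaphthalen-1-ol; 3 N-bromosuccinimide
Product: 4 4-bromo-8-methoxynaphthalen-1-ol
Conditions: 3 (1.0 equiv), MeCN, −20 to 0 °C, dark
Reagents that add atoms: none
Why: Electrophilic aromatic bromination; in a polar solvent without an amine, 1-naphthols react at the α-carbon para to the hydroxyl, and the phenol ring is more activated than the anisole ring, so C4 should be the main site with one equivalent of 3 at low temperature.

Step 3
Reactants: 4 4-bromo-8-methoxynaphthalen-1-ol
Product: 5 1-bromo-5-methoxy-4-(methoxymethoxy)naphthalene
Conditions: NaH (1.2 equiv), DMF, 0 °C; MOMCl (1.2 equiv), 0 °C to rt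
Reagents that add atoms: chloromethyl methyl ether (MOMCl), COCCl
Why: O-alkylation of the sodium naphthoxide with MOMCl (Williamson-type acetal formation); full deprotonation with NaH breaks the peri hydrogen bond that would slow an amine-base protocol.

Step 4
Reactants: 5 1-bromo-5-methoxy-4-(methoxymethoxy)naphthalene
Product: 6 2-[5-methoxy-4-(methoxymethoxy)naphthalen-1-yl]-4,4,5,5-tetramethyl-1,3,2-dioxaborolane
Conditions: B2pin2 (1.2 equiv), Pd(dppf)Cl2 (3 mol %), KOAc (3 equiv), 1,4-dioxane, 90 °C, Ar
Reagents that add atoms: bis(pinacolato)diboron, CC1(C)OB(OC1(C)C)B1OC(C)(C)C(C)(C)O1
Why: Miyaura borylation of an aryl bromide; KOAc is too weak a base to drive Suzuki homocoupling, and the acetal and methyl ether are inert.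

Step 5
Reactants: 6 2-[5-methoxy-4-(methoxymethoxy)naphthalen-1-yl]-4,4,5,5-tetramethyl-1,3,2-dioxaborolane; 4 4-bromo-8-methoxynaphthalen-1-ol
Product: 7 5,5′-dimethoxy-4′-(methoxymethoxy)-[1,1′-binaphthalen]-4-ol
Conditions: 6 (1.2 equiv), Pd(OAc)2 (3 mol %), SPhos (6 mol %), K3PO4 (3 equiv), toluene/H2O 10:1, 90 °C, degassed
Reagents that add atoms: none
Why: Suzuki–Miyaura cross-coupling forming the C4(B)–C4(C) bond; the dialkylbiarylphosphine supports oxidative addition to the electron-rich, phenoxide-bearing bromide and the union of two peri-substituted naphthyl partners, and the product emerges with exactly one free hydroxyl (unit B) and one MOM ether (unit C).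

Step 6
Reactants: 2 8-methoxynaphthalen-1-ol; 3 N-bromosuccinimide
Product: 8 2-bromo-8-methoxynaphthalen-1-ol
Conditions: 3 (1.0 equiv, slow addition), iPr2NH (10 mol %), CH2Cl2, 0 °C, dark
Reagents that add atoms: none
Why: Amine-catalysed ortho-bromination of a phenol; the N-bromoamine formed from 3 and iPr2NH associates with the phenolic oxygen and delivers bromine to the neighbouring carbon, which in a non-polar solvent turns 1-naphthols into their 2-bromides instead of the 4-bromides.

Step 7
Reactants: 8 2-bromo-8-methoxynaphthalen-1-ol; 9 dichlorodi(propan-2-yl)silane; 7 5,5′-dimethoxy-4′-(methoxymethoxy)-[1,1′-binaphthalen]-4-ol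
Product: 11 [(2-bromo-8-methoxynaphthalen-1-yl)oxy]{[5,5′-dimethoxy-4′-(methoxymethoxy)-[1,1′-binaphthalen]-4-yl]oxy}di(propan-2-yl)silane, via aryloxychlorosilane 10 (not isolated)
Conditions: 9 (1.3 equiv), Et3N, DMAP (10 mol %), CH2Cl2, 0 °C to rt; excess 9 removed in vacuo; then 7 (0.9 equiv), Et3N, DMAP, CH2Cl2, rt to 40 °C
Reagents that add atoms: none
Why: Two successive O-silylations (nucleophilic substitution at silicon); after the first chloride of 9 is displaced by the hindered naphthoxide of 8, the aryloxychlorosilane 10 is much less electrophilic and should persist until 7 is added with DMAP, and pumping off excess 9 in between prevents symmetrical silanes of 7.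

Step 8
Reactants: 11 [(2-bromo-8-methoxynaphthalen-1-yl)oxy]{[5,5′-dimethoxy-4′-(methoxymethoxy)-[1,1′-binaphthalen]-4-yl]oxy}di(propan-2-yl)silane
Product: 12 cyclic di(propan-2-yl)silylene diether of 8,8′-dimethoxy-4-[5-methoxy-4-(methoxymethoxy)naphthalen-1-yl]-[2,2′-binaphthalene]-1,1′-diol (seven-membered 1,3,2-dioxasilepine ring spanning the C1 oxygens of units A and B)
Conditions: Pd(OAc)2 (10 mol %), PCy3·HBF4 (20 mol %), Cs2CO3 (2 equiv), PivOH (30 mol %), p-xylene (0.03 M), 130 °C, Ar
Reagents that add atoms: none
Why: Intramolecular direct arylation across a temporary silicon tether: zerovalent palladium formed from Pd(OAc)2 and PCy3 inserts into the C2–Br bond of unit A, bromide is exchanged for pivalate or carbonate, and concerted metalation–deprotonation at C2–H of unit B gives a diarylpalladium species in an eight-membered palladacycle. Reductive elimination forms the C2(A)–C2(B) bond and contracts the palladacycle to the seven-membered dioxasilepine ring (C1(A), C2(A), C2(B), C1(B), O, Si, O), so the ring closes by C–C bond formation between two sp2 carbons held 1,7 to each other by the O–Si–O bridge. The closest known reaction type is the silicon-tethered intramolecular C–H arylation of mixed bis(aryloxy)dialkylsilanes with an ortho-bromoaryl partner, which gives unsymmetrical 2,2′-biaryldiols after desilylation. No stereocentre is formed, and the new axis carries no stereochemical information that matters for 14. Site selectivity on unit A is fixed by the bromide; on unit B the tether reaches only a carbon ortho to the silyloxy oxygen, and C2 is the single C–H there because the other ortho carbon is the ring fusion C8a and the para carbon C4 carries unit C. Unit C and the distal rings are out of reach of a three-atom bridge, and dilution suppresses intermolecular arylation. The branched isopropyl groups and the non-polar medium shield the Si–O bonds from carbonate, and the MOM and methyl ethers are inert to base and catalyst.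

Step 9
Reactants: 12 cyclic di(propan-2-yl)silylene diether (bridged trimer)
Product: 13 8,8′-dimethoxy-4-[5-methoxy-4-(methoxymethoxy)naphthalen-1-yl]-[2,2′-binaphthalene]-1,1′-diol
Conditions: Bu4NF (2.2 equiv), AcOH (2.2 equiv), THF, 0 °C, Ar
Reagents that add atoms: none
Why: Fluoride-induced cleavage of both aryl Si–O bonds, driven by Si–F bond formation; buffering with AcOH keeps the liberated electron-rich naphthoxides protonated and so limits air oxidation, and the MOM ether is untouched.

Step 10
Reactants: 13 8,8′-dimethoxy-4-[5-methoxy-4-(methoxymethoxy)naphthalen-1-yl]-[2,2′-binaphthalene]-1,1′-diol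
Product: 14 4-(4-hydroxy-5-methoxynaphthalen-1-yl)-8,8′-dimethoxy-[2,2′-binaphthalene]-1,1′-diol (target)
Conditions: HCl (2 M in MeOH), THF/MeOH, 40 °C, Ar; degassed work-up
Reagents that add atoms: none
Why: Acid-catalysed transacetalisation of the MOM ether with methanol; no base or oxidant is present, and aryl methyl ethers and the biaryl bonds are stable to dilute HCl.

## Compound list

1 | naphthalene-1,8-diol | Oc1cccc2cccc(O)c12 | starting material
2 | 8-methoxynaphthalen-1-ol | COc1cccc2cccc(O)c12 | intermediate
3 | N-bromosuccinimide | O=C1CCC(=O)N1Br | starting material
4 | 4-bromo-8-methoxynaphthalen-1-ol | COc1cccc2c(Br)ccc(O)c12 | intermediate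
5 | 1-bromo-5-methoxy-4-(methoxymethoxy)naphthalene | COCOc1ccc(Br)c2cccc(OC)c12 | intermediate
6 | 2-[5-methoxy-4-(methoxymethoxy)naphthalen-1-yl]-4,4,5,5-tetramethyl-1,3,2-dioxaborolane | COCOc1ccc(B2OC(C)(C)C(C)(C)O2)c2cccc(OC)c12 | intermediate
7 | 5,5′-dimethoxy-4′-(methoxymethoxy)-[1,1′-binaphthalen]-4-ol | COCOc1ccc(-c2ccc(O)c3c(OC)cccc23)c2cccc(OC)c12 | intermediate
8 | 2-bromo-8-methoxynaphthalen-1-ol | COc1cccc2ccc(Br)c(O)c12 | intermediate
9 | dichlorodi(propan-2-yl)silane | CC(C)[Si](Cl)(Cl)C(C)C | starting material
10 | chloro[(2-bromo-8-methoxynaphthalen-1-yl)oxy]di(propan-2-yl)silane | COc1cccc2ccc(Br)c(O[Si](Cl)(C(C)C)C(C)C)c12 | intermediate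
11 | [(2-bromo-8-methoxynaphthalen-1-yl)oxy]{[5,5′-dimethoxy-4′-(methoxymethoxy)-[1,1′-binaphthalen]-4-yl]oxy}di(propan-2-yl)silane | COc1cccc2ccc(Br)c(O[Si](C(C)C)(C(C)C)Oc3ccc(-c4ccc(OCOC)c5c(OC)cccc45)c4cccc(OC)c34)c12 | intermediate
12 | cyclic di(propan-2-yl)silylene diether of 13 (silylene-bridged trimer) | COc1cccc2ccc3-c4cc(-c5ccc(OCOC)c6c(OC)cccc56)c5cccc(OC)c5c4O[Si](C(C)C)(C(C)C)Oc3c12 | intermediate
13 | 8,8′-dimethoxy-4-[5-methoxy-4-(methoxymethoxy)naphthalen-1-yl]-[2,2′-binaphthalene]-1,1′-diol | COc1cccc2ccc(-c3cc(-c4ccc(OCOC)c5c(OC)cccc45)c4cccc(OC)c4c3O)c(O)c12 | intermediate
14 | 4-(4-hydroxy-5-methoxynaphthalen-1-yl)-8,8′-dimethoxy-[2,2′-binaphthalene]-1,1′-diol | COc1cccc2ccc(-c3cc(-c4ccc(O)c5c(OC)cccc45)c4cccc(OC)c4c3O)c(O)c12 | target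

## Step count and least certain steps

Total step count: 10. Longest linear sequence: 9 steps (steps 1, 2, 3, 4, 5, 7, 8, 9, 10); step 6 is the side branch that supplies 8.

Step 8 (key step). Two processes compete with the ring-closing C–H metalation. One is base-induced cleavage of an aryl Si–O bond at 130 °C, which destroys the tether before the two carbons are joined. The other is hydrodebromination of the arylpalladium intermediate if metalation of the electron-rich C2–H of unit B is slow. The two peri methoxy groups also crowd the conformer the eight-membered palladacycle needs. The fallback replaces the tethered C–H arylation by an intermolecular Suzuki–Miyaura coupling; it sets out from 7 and 8 and comes back at 14. Bromination of 7 with NBS at low temperature can only go ortho to the free hydroxyl, because the para carbon carries unit C, and should give 3-bromo-5,5′-dimethoxy-4′-(methoxymethoxy)-[1,1′-binaphthalen]-4-ol F1. NaH and MOMCl then give 3-bromo-5,5′-dimethoxy-4,4′-bis(methoxymethoxy)-1,1′-binaphthalene F2. In parallel, 8 is protected with NaH and MOMCl as 2-bromo-8-methoxy-1-(methoxymethoxy)naphthalene F3. Bromine–lithium exchange (n-BuLi, THF, −78 °C) and trapping with iPrOBpin give 2-[8-methoxy-1-(methoxymethoxy)naphthalen-2-yl]-4,4,5,5-tetramethyl-1,3,2-dioxaborolane F4. Coupling of F2 with F4 (Pd(OAc)2, SPhos, K3PO4, toluene/H2O, 90 °C) should give the tris(methoxymethyl) ether of the target F5, and HCl in MeOH removes all three acetals to reach 14.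

Step 6. The likely failure is loss of ortho selectivity: the peri methoxy group already holds the phenolic hydrogen, which may weaken the association with the N-bromoamine, so that para bromination or dibromination takes over. The fallback sets the regiochemistry by directed ortho-metalation; it sets out from 2 and comes back at 8. Protection of 2 (NaH, MOMCl) gives 1-methoxy-8-(methoxymethoxy)naphthalene F6. Lithiation with n-BuLi/TMEDA should occur at C2, because the acetal outranks the methyl ether as a directing group and both peri positions are substituted. Quenching with 1,2-dibromoethane at −78 °C should then give 2-bromo-8-methoxy-1-(methoxymethoxy)naphthalene F3 (the bromide also used in the fallback to step 8), and HCl in MeOH releases 8.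

Step 7. The likely failures are double displacement on 9 (giving the symmetrical bis-ether of 8), hydrolysis of the chlorosilane during handling, and a slow second displacement at a silicon already carrying two isopropyl groups and a peri- and ortho-substituted aryloxy group. The fallback introduces silicon as a hydrosilane, which cannot over-react, and activates it only afterwards; it sets out from 8 and 7 and comes back at 11. Silylation of 8 with chlorodi(propan-2-yl)silane, iPr2Si(H)Cl (Et3N, DMAP, CH2Cl2), gives the isolable [(2-bromo-8-methoxynaphthalen-1-yl)oxy]di(propan-2-yl)silane F7. NBS in CH2Cl2 at 0 °C converts the Si–H bond into the Si–Br bond of bromo[(2-bromo-8-methoxynaphthalen-1-yl)oxy]di(propan-2-yl)silane F8, which is used in the flask. Addition of 7 with Et3N and DMAP should then give 11.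

Step 5. The likely failures are slow oxidative addition into the bromide once its hydroxyl is deprotonated, and protodeboronation of the electron-rich boronate 6 during the longer reaction time this causes. The fallback forms the same bond by oxidative phenol coupling; it sets out from 2 and comes back at 7. Oxidation of 2 with Ag2O in CH2Cl2, with a Na2S2O4 wash to return any over-oxidised binaphthoquinone, should give 5,5′-dimethoxy-[1,1′-binaphthalene]-4,4′-diol F9 after separation from ortho-linked isomers. One equivalent each of NaH and MOMCl then gives 7, with recovered diol and bis-ether recycled. The regioisomer separation and the statistical monoprotection are the reasons this path is only the reserve.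

## Further compounds

F1 | step 8 | 3-bromo-5,5′-dimethoxy-4′-(methoxymethoxy)-[1,1′-binaphthalen]-4-ol | COCOc1ccc(-c2cc(Br)c(O)c3c(OC)cccc23)c2cccc(OC)c12
F2 | step 8 | 3-bromo-5,5′-dimethoxy-4,4′-bis(methoxymethoxy)-1,1′-binaphthalene | COCOc1ccc(-c2cc(Br)c(OCOC)c3c(OC)cccc23)c2cccc(OC)c12
F3 | step 8 | 2-bromo-8-methoxy-1-(methoxymethoxy)naphthalene | COCOc1c(Br)ccc2cccc(OC)c12
F4 | step 8 | 2-[8-methoxy-1-(methoxymethoxy)naphthalen-2-yl]-4,4,5,5-tetramethyl-1,3,2-dioxaborolane | COCOc1c(B2OC(C)(C)C(C)(C)O2)ccc2cccc(OC)c12
F5 | step 8 | tris(methoxymethyl) ether of the target | COCOc1c(-c2cc(-c3ccc(OCOC)c4c(OC)cccc34)c3cccc(OC)c3c2OCOC)ccc2cccc(OC)c12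
F6 | step 6 | 1-methoxy-8-(methoxymethoxy)naphthalene | COCOc1cccc2cccc(OC)c12
F7 | step 7 | [(2-bromo-8-methoxynaphthalen-1-yl)oxy]di(propan-2-yl)silane | COc1cccc2ccc(Br)c(O[SiH](C(C)C)C(C)C)c12
F8 | step 7 | bromo[(2-bromo-8-methoxynaphthalen-1-yl)oxy]di(propan-2-yl)silane | COc1cccc2ccc(Br)c(O[Si](Br)(C(C)C)C(C)C)c12
F9 | step 5 | 5,5′-dimethoxy-[1,1′-binaphthalene]-4,4′-diol | COc1cccc2c(-c3ccc(O)c4c(OC)cccc34)ccc(O)c12
A1 | alternative 1 | 5-bromo-8-methoxy-2-aryl-1-naphthyl acetate, bis-benzyl ether (aryl = B–C dimer) | CC(=O)Oc1c(-c2cc(-c3ccc(OCc4ccccc4)c4c(OC)cccc34)c3cccc(OC)c3c2OCc2ccccc2)ccc2c(Br)ccc(OC)c12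
A2 | alternative 1 | (Z)-4-(2-bromo-5-methoxyphenyl)-2-aryl-but-3-enoic acid, bis-benzyl ether (aryl = B–C dimer) | OC(=O)C(/C=C\c1cc(OC)ccc1Br)c1cc(-c2ccc(OCc3ccccc3)c3c(OC)cccc23)c2cccc(OC)c2c1OCc1ccccc1
A3 | alternative 2 | 8-methoxy-2-[8-methoxy-1-(methoxymethoxy)naphthalen-2-yl]-4-[5-methoxy-4-(methoxymethoxy)naphthalen-1-yl]-3,4-dihydronaphthalen-1(2H)-one (mixture of diastereomers) | COc1cccc2c1C(=O)C(c1ccc3cccc(OC)c3c1OCOC)CC2c1ccc(OCOC)c2c(OC)cccc12
A4 | alternative 2 | 5-methoxy-8-[5-methoxy-4-(methoxymethoxy)naphthalen-1-yl]bicyclo[4.2.0]octa-1,3,5-trien-7-one | COc1cccc2c1C(=O)C2c1ccc(OCOC)c2c(OC)cccc12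
A5 | alternative 2 | 1-[8-methoxy-1-(methoxymethoxy)naphthalen-2-yl]vinyllithium | [Li]C(=C)c1ccc2cccc(OC)c2c1OCOC
A6 | alternative 3 | trimer with free unit A hydroxyl and MOM ethers on units B and C | COc1cccc2ccc(-c3cc(-c4ccc(OCOC)c5c(OC)cccc45)c4cccc(OC)c4c3OCOC)c(O)c12
A7 | alternative 3 | 8-methoxy-1H-isochromen-1-one (8-methoxyisocoumarin) | COc1cccc2ccoc(=O)c12
A8 | alternative 3 | {[5,5′-dimethoxy-4,4′-bis(methoxymethoxy)-[1,1′-binaphthalen]-3-yl]methyl}magnesium chloride | COCOc1c(C[Mg]Cl)cc(-c2ccc(OCOC)c3c(OC)cccc23)c2cccc(OC)c12
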